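**Retrosynthetic overview**

1. The 1,4-dioxane is cut at both C–O bonds (retro hetero-Diels–Alder). This gives the triterpenoid o-quinone, a tautomer of pristimerin with 8β-H, and a ring-fused cyclopentadiene of the nor-guaiane half. The five-membered ring is therefore made one oxidation level higher, as a diene.
2. Enabling feature: in the five-membered ring the two cis C–O carbons C3′ and C4′ lie next to the tetrasubstituted C1′=C5′ bond shared with the seven-membered ring, and C2′ is a methylene. C1′ (sp2, flanked by C2′H2 and C10′) is the former spiro carbon of a cyclobutene, and C5′ the former carbinol carbon beside it (1,2-vinyl shift, four- to five-membered).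
3. Sesquiterpenoid half: (S)-carvone → trans-dihydrocarvone → one-carbon homologation (seven-membered ring) → α-hydroxylation → spiro-cyclobutanone at the former carbonyl carbon → cyclobutene → carbinol.
4. Triterpenoid half: pristimerin → 1,6-hydrazide addition and allylic diazene rearrangement (sets C8–H, aromatises ring A, moves the alkene to C6=C7) → o-quinone.
5. Ring order: seven-membered ring (step 2), four-membered ring (step 5), then in step 11 the five-membered ring (from the four-membered one) and the dioxane ring.

Key step: step 11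

Remark (locants): triterpenoid half in friedelane numbering; sesquiterpenoid half in guaiane numbering with primes (C1′=C5′ ring-fusion alkene, C2′ methylene, C3′–O2, C4′–O3, C7′ isopropenyl, C10′ methyl).
Remark (assumption): pristimerin, a commercial natural product, is taken as the starting material for the triterpenoid half.
Remark (transient centres): in 4–10 and 16 the carbinol carbon (later C5′) and the spiro carbon (later C1′) are epimer mixtures and are drawn without configuration, because both become sp2 in step 11.

**Route**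

Step 1
Reactants: 1 (S)-(+)-carvone
Product: 2 (2S,5S)-2-methyl-5-(prop-1-en-2-yl)cyclohexan-1-one (trans-dihydrocarvone)
Conditions: LiBH(s-Bu)3, THF, −78 °C; H2O; then NaOMe (cat.), MeOH, rt
Reagents that add atoms: none
Why: Conjugate (1,4) hydride reduction of the enone leaves C5 untouched, and the new C2 centre is set by base equilibration to the trans-2,5-diequatorial ketone.

Step 2
Reactants: 2 trans-dihydrocarvone
Product: 3 (2S,5S)-2-methyl-5-(prop-1-en-2-yl)cycloheptan-1-one
Conditions: TMSCHN2, BF3·OEt2, CH2Cl2, −78 → −40 °C; then 1 M HCl, THF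
Reagents that add atoms: (trimethylsilyl)diazomethane, C[Si](C)(C)C=[N+]=[N-]
Why: Lewis acid promoted diazoalkane homologation (Tiffeneau–Demjanov-type 1,2-shift) in which the less substituted α-methylene should migrate, so the CHMe carbon stays next to the carbonyl with its configuration untouched; the α-silyl group is lost on acidic work-up.

Step 3
Reactants: 3 (2S,5S)-2-methyl-5-(prop-1-en-2-yl)cycloheptan-1-one
Product: 4 (4S,7S)-2-hydroxy-7-methyl-4-(prop-1-en-2-yl)cycloheptan-1-one (C2 epimers)
Conditions: LiN(i-Pr)2, THF, −78 °C; then 2-(phenylsulfonyl)-3-phenyloxaziridine, −78 °C; H2O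
Reagents that add atoms: 2-(phenylsulfonyl)-3-phenyloxaziridine, O=S(=O)(N1OC1c1ccccc1)c1ccccc1
Why: Kinetic deprotonation at the less substituted α-carbon and electrophilic enolate hydroxylation (Davis oxidation); the CHMe centre is not deprotonated, and the new carbinol centre forms as a mixture that is erased in step 11.

Step 4
Reactants: 4 α-hydroxy ketone
Product: 5 (4S,7S)-7-methyl-4-(prop-1-en-2-yl)-2-(triethylsilyloxy)cycloheptan-1-one
Conditions: Et3SiCl, imidazole, DMF, 0 °C → rt
Reagents that add atoms: chlorotriethylsilane, CC[Si](Cl)(CC)CC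
Why: Standard O-silylation masks the ketol for the basic steps 5 and 6 and is removed in step 8.

Step 5
Reactants: 5 silyloxy ketone
Product: 7 (7S,10S)-10-methyl-7-(prop-1-en-2-yl)-5-(triethylsilyloxy)spiro[3.6]decan-1-one, via oxaspiropentane 6 (not isolated)
Conditions: cyclopropyldiphenylsulfonium tetrafluoroborate, KN(SiMe3)2, DME, −45 °C; 5, −45 → 0 °C; then LiBF4 (cat.), benzene, rt
Reagents that add atoms: cyclopropyldiphenylsulfonium tetrafluoroborate, c1ccc(cc1)[S+](C1CC1)c1ccccc1.F[B-](F)(F)F
Why: Trost spiroannulation, in which the sulfonium cyclopropylide adds to the ketone and closes to 6, whose Lewis acid opening (cyclopropylcarbinyl to cyclobutyl shift) gives the cyclobutanone with its carbonyl next to the new spiro carbon; that spiro centre may form as a mixture and is erased in step 11.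

Step 6
Reactants: 7 spiro-cyclobutanone
Product: 8 (7S,10S)-10-methyl-7-(prop-1-en-2-yl)-5-(triethylsilyloxy)spiro[3.6]dec-1-en-1-yl trifluoromethanesulfonate
Conditions: PhNTf2, KN(SiMe3)2 (added last), THF, −78 °C; H2O
Reagents that add atoms: N-phenylbis(trifluoromethanesulfonimide), O=S(=O)(N(c1ccccc1)S(=O)(=O)C(F)(F)F)C(F)(F)F
Why: Enol triflate formation is regiospecific because the cyclobutanone has only one α-methylene, the other α-carbon being the quaternary spiro carbon.

Step 7
Reactants: 8 cyclobutenyl triflate
Product: 9 triethyl{[(7S,10S)-10-methyl-7-(prop-1-en-2-yl)spiro[3.6]dec-1-en-5-yl]oxy}silane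
Conditions: Pd(OAc)2 (cat.), PPh3, HCO2H, Bu3N, DMF, 60 °C
Reagents that add atoms: none
Why: Palladium-catalysed formate reduction of the enol triflate (oxidative addition, formate exchange, decarboxylation, C–H reductive elimination) gives the cyclobutene and should leave the isopropenyl group alone.

Step 8
Reactants: 9 silyl ether
Product: 10 (7S,10S)-10-methyl-7-(prop-1-en-2-yl)spiro[3.6]dec-1-en-5-ol
Conditions: Bu4NF, THF, 0 °C
Reagents that add atoms: none
Why: Fluoride-mediated desilylation frees the carbinol that triggers the ring expansion in step 11.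

Step 9
Reactants: 11 pristimerin
Product: 14 methyl 2,3-dihydroxy-8β-H-24-nor-D:A-friedooleana-1,3,5(10),6-tetraen-29-oate, via 6β-tosylhydrazino catechol 12 (not isolated), via 6β-diazenyl catechol 13 (not isolated)
Conditions: TsNHNH2, AcOH (cat.), degassed THF, 0 °C → rt; then NaOAc, 50 °C, argon
Reagents that add atoms: none
Why: Proposed new method: the hydrazide NH2 should add 1,6 to the extended quinone methide at C6 on the β face (axial entry on the ring-B half-boat that the chair of ring C imposes, syn to the C9 methyl, as expected for soft nucleophiles on this chromophore) to give 12, acetate-induced loss of sulfinate gives the allylic diazene 13, and its retro-ene loss of N2 delivers hydrogen suprafacially to C8 on the β face while the alkene moves to C6=C7, which sets C8 and leaves the catechol; the closest known reaction types are heteroatom 1,6-additions to quinone methides and the allylic diazene rearrangement of N-allyl-N′-sulfonylhydrazines (Kabalka and Myers transpositions).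

Step 10
Reactants: 14 catechol
Product: 15 methyl 2,3-dioxo-8β-H-24-nor-D:A-friedooleana-1(10),4,6-trien-29-oate (o-quinone)
Conditions: Ag2O, Na2SO4, Et2O, 0 °C, dark; filtered through Celite and used at once
Reagents that add atoms: none
Why: Neutral two-electron oxidation of the catechol to the o-quinone; the product is kept cold and free of base because deprotonation at C8 would tautomerise it to 11 and erase C8.

Step 11
Reactants: 10 spiro-cyclobutenyl carbinol; 15 o-quinone
Product: 18 CNP0149558.1, via secondary triflate 16 (not isolated), via cyclopentadiene 17 (not isolated)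
Conditions: Tf2O, 2,6-di-tert-butyl-4-methylpyridine, CH2Cl2, −78 → −30 °C; then 15 in CH2Cl2, −30 → 0 °C
Reagents that add atoms: none
Why: Proposed new method: triflation of the neopentyl-type alcohol gives 16, which should ionise with participation of the cyclobutene π bond, so that the vinyl carbon shifts from the spiro carbon to the carbinol carbon (cyclobutenylcarbinyl to cyclopentenyl cation) and the tertiary cation loses the ring-fusion proton to give the C1′=C5′/C3′=C4′ diene 17, which is trapped cold by 15 in an inverse-electron-demand hetero-Diels–Alder reaction across C3′=C4′. The closest known reaction types are the solvolytic cyclobutenylmethyl to cyclopentenyl rearrangement, the acid-induced conversion of spiro[3.n] carbinols into ring-fused alkenes, and the [4+2] addition of o-quinones to cyclopentadienes that gives cis-fused 1,4-benzodioxanes. The cyclopentene ring is closed by the 1,2-shift (ring expansion of the four-membered ring) and the dioxane ring by a suprafacial [4+2] cycloaddition of the O=C–C=O unit. C3′ and C4′ come out cis from the suprafacial addition, and their absolute sense should be set by the pseudo-axial C10′ methyl on the adjacent allylic carbon, which directs the quinone to the opposite face. The step needs vinyl rather than methylene migration (secured by π participation), proton loss toward the conjugated diene and trapping before 1,5-hydrogen shifts (low temperature, reactive quinone), and bonding of O2 to the diene terminus C3′ with O3 on C4′ (C3′ has the larger HOMO coefficient and less hindrance, and the C4 methyl flanks O3). Any carbocyclic [4+2] adduct should funnel to the aromatic benzodioxane by [3,3] shift.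

**Compound list**

1 | (S)-(+)-carvone, (5S)-2-methyl-5-(prop-1-en-2-yl)cyclohex-2-en-1-one | C=C(C)[C@H]1CC=C(C)C(=O)C1 | starting material
2 | (2S,5S)-2-methyl-5-(prop-1-en-2-yl)cyclohexan-1-one | C=C(C)[C@H]1CC[C@H](C)C(=O)C1 | intermediate
3 | (2S,5S)-2-methyl-5-(prop-1-en-2-yl)cycloheptan-1-one | C=C(C)[C@H]1CC[C@H](C)C(=O)CC1 | intermediate
4 | (4S,7S)-2-hydroxy-7-methyl-4-(prop-1-en-2-yl)cycloheptan-1-one, C2 epimers | C=C(C)[C@H]1CC[C@H](C)C(=O)C(O)C1 | intermediate
5 | (4S,7S)-7-methyl-4-(prop-1-en-2-yl)-2-(triethylsilyloxy)cycloheptan-1-one, C2 epimers | C=C(C)[C@H]1CC[C@H](C)C(=O)C(O[Si](CC)(CC)CC)C1 | intermediate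
6 | oxaspiropentane: epoxide spiro-linking the former carbonyl carbon of 5 to a cyclopropane carbon | C=C(C)[C@H]1CC[C@H](C)C2(OC23CC3)C(O[Si](CC)(CC)CC)C1 | intermediate (not isolated)
7 | (7S,10S)-10-methyl-7-(prop-1-en-2-yl)-5-(triethylsilyloxy)spiro[3.6]decan-1-one, C4/C5 epimers | C=C(C)[C@H]1CC[C@H](C)C2(C(=O)CC2)C(O[Si](CC)(CC)CC)C1 | intermediate
8 | (7S,10S)-10-methyl-7-(prop-1-en-2-yl)-5-(triethylsilyloxy)spiro[3.6]dec-1-en-1-yl trifluoromethanesulfonate | C=C(C)[C@H]1CC[C@H](C)C2(C(OS(=O)(=O)C(F)(F)F)=CC2)C(O[Si](CC)(CC)CC)C1 | intermediate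
9 | triethyl{[(7S,10S)-10-methyl-7-(prop-1-en-2-yl)spiro[3.6]dec-1-en-5-yl]oxy}silane | C=C(C)[C@H]1CC[C@H](C)C2(C=CC2)C(O[Si](CC)(CC)CC)C1 | intermediate
10 | (7S,10S)-10-methyl-7-(prop-1-en-2-yl)spiro[3.6]dec-1-en-5-ol | C=C(C)[C@H]1CC[C@H](C)C2(C=CC2)C(O)C1 | intermediate
11 | pristimerin | CC1=C(O)C(=O)C=C2C1=CC=C1[C@@]2(C)CC[C@@]2(C)[C@@H]3C[C@](C)(C(=O)OC)CC[C@]3(C)CC[C@]12C | starting material
12 | methyl 2,3-dihydroxy-6β-(2-tosylhydrazinyl)-24-nor-D:A-friedooleana-1,3,5(10),7-tetraen-29-oate | Cc1c(O)c(O)cc2c1[C@H](NNS(=O)(=O)c1ccc(C)cc1)C=C1[C@@]2(C)CC[C@@]2(C)[C@@H]3C[C@](C)(C(=O)OC)CC[C@]3(C)CC[C@]12C | intermediate (not isolated)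
13 | methyl 6β-diazenyl-2,3-dihydroxy-24-nor-D:A-friedooleana-1,3,5(10),7-tetraen-29-oate | Cc1c(O)c(O)cc2c1[C@H](N=N)C=C1[C@@]2(C)CC[C@@]2(C)[C@@H]3C[C@](C)(C(=O)OC)CC[C@]3(C)CC[C@]12C | intermediate (not isolated)
14 | methyl 2,3-dihydroxy-8β-H-24-nor-D:A-friedooleana-1,3,5(10),6-tetraen-29-oate | Cc1c(O)c(O)cc2c1C=C[C@@H]1[C@@]2(C)CC[C@@]2(C)[C@@H]3C[C@](C)(C(=O)OC)CC[C@]3(C)CC[C@]12C | intermediate
15 | methyl 2,3-dioxo-8β-H-24-nor-D:A-friedooleana-1(10),4,6-trien-29-oate | O=C1C(=O)C=C2C(=C1C)C=C[C@@H]1[C@@]2(C)CC[C@@]2(C)[C@@H]3C[C@](C)(C(=O)OC)CC[C@]3(C)CC[C@]12C | intermediate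
16 | (7S,10S)-10-methyl-7-(prop-1-en-2-yl)spiro[3.6]dec-1-en-5-yl trifluoromethanesulfonate | C=C(C)[C@H]1CC[C@H](C)C2(C=CC2)C(OS(=O)(=O)C(F)(F)F)C1 | intermediate (not isolated)
17 | (5S,8S)-8-methyl-5-(prop-1-en-2-yl)-1,4,5,6,7,8-hexahydroazulene | C=C(C)[C@H]1CC[C@H](C)C2=C(C1)C=CC2 | intermediate (not isolated)
18 | CNP0149558.1: cis-fused 1,4-benzodioxane from O2/O3 of 14 and C3′/C4′ of the (7′S,10′S)-nor-guaia-1′(5′),11′-diene unit | C=C(C)[C@H]1CC[C@H](C)C2=C(C1)[C@@H]1Oc3c(cc4c(c3C)C=C[C@@H]3[C@@]4(C)CC[C@@]4(C)[C@@H]5C[C@](C)(C(=O)OC)CC[C@]5(C)CC[C@]34C)O[C@@H]1C2 | target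

**Step count and risks**

Total steps: 11. Longest linear sequence: 9 steps (steps 1–8 and 11, from (S)-carvone); the triterpenoid branch is steps 9–11.

Step 11 (proposed). What may go wrong: loss of positional integrity of the diene (proton loss toward C2′, or 1,5-hydrogen shifts before trapping), and insufficient regio- or facial discrimination in the cycloaddition. The fallback uses known reactions, sets out from 7 and 14, and returns at 18. Compound 7 is desilylated with Bu4NF to the spiro ketol F1. Tf2O with 2,6-di-tert-butyl-4-methylpyridine then induces a 1,2-acyl shift of the cyclobutanone carbonyl carbon to the carbinol carbon (vinylcyclobutanone-type ring expansion, again four- to five-membered) and loss of the α-proton, giving the ring-fused cyclopentenone F2. Kinetic deprotonation with LiN(i-Pr)2 and hydroxylation with the enantiomer of (camphorsulfonyl)oxaziridine that gives the (2S)-alcohol should provide the hydroxy enone F3 under reagent control. Mitsunobu coupling (PPh3, DIAD) with catechol 14 at its less hindered 2-OH should give, with inversion, the aryl ether F4. Luche reduction (NaBH4, CeCl3, MeOH, −78 °C) gives the allylic alcohol F5. Catalytic camphorsulfonic acid in CH2Cl2 ionises the allylic alcohol, and the tethered 3-OH closes the dioxane cis to the existing C–O bond to give 18. Regiochemistry then rests on two separate etherifications and C3′ on the reagent.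

Step 9 (proposed). What may go wrong: reversal of the 1,6-addition faster than sulfinate loss, or addition on the α face, which would give the C8 epimer.

Step 5. What may go wrong: enolisation of the hindered ketone by the basic ylide instead of addition, with epimerisation at the CHMe carbon. The fallback sets out from 5 and returns at 7. The organocerium reagent made from 1-lithiocyclopropyl phenyl sulfide and CeCl3 adds to 5 at −78 °C to give the cyclopropyl carbinol F6. Aqueous HBF4 in Et2O induces the cyclopropylcarbinyl to cyclobutyl ring expansion with loss of thiophenol and of the silyl group, giving ketol F1 (the same compound as in the first fallback). Resilylation (Et3SiCl, imidazole) gives 7.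

Further compounds
F1 | step 11 | (7S,10S)-5-hydroxy-10-methyl-7-(prop-1-en-2-yl)spiro[3.6]decan-1-one, C4/C5 epimers | C=C(C)[C@H]1CC[C@H](C)C2(C(=O)CC2)C(O)C1
F2 | step 11 | (4S,7S)-4-methyl-7-(prop-1-en-2-yl)-3,4,5,6,7,8-hexahydroazulen-1(2H)-one | C=C(C)[C@H]1CC[C@H](C)C2=C(C1)C(=O)CC2
F3 | step 11 | (2S,4S,7S)-2-hydroxy-4-methyl-7-(prop-1-en-2-yl)-3,4,5,6,7,8-hexahydroazulen-1(2H)-one | C=C(C)[C@H]1CC[C@H](C)C2=C(C1)C(=O)[C@@H](O)C2
F4 | step 11 | 2-O-[(2R,4S,7S)-4-methyl-1-oxo-7-(prop-1-en-2-yl)-1,2,3,4,5,6,7,8-octahydroazulen-2-yl] ether of catechol 14 | C=C(C)[C@H]1CC[C@H](C)C2=C(C1)C(=O)[C@H](Oc1cc3c(c(C)c1O)C=C[C@@H]1[C@@]3(C)CC[C@@]3(C)[C@@H]4C[C@](C)(C(=O)OC)CC[C@]4(C)CC[C@]13C)C2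
F5 | step 11 | allylic alcohol from 1,2-reduction of F4 (1-hydroxy, drawn cis to the aryloxy group) | C=C(C)[C@H]1CC[C@H](C)C2=C(C1)[C@H](O)[C@H](Oc1cc3c(c(C)c1O)C=C[C@@H]1[C@@]3(C)CC[C@@]3(C)[C@@H]4C[C@](C)(C(=O)OC)CC[C@]4(C)CC[C@]13C)C2
F6 | step 5 | (4S,7S)-7-methyl-1-[1-(phenylsulfanyl)cyclopropyl]-4-(prop-1-en-2-yl)-2-(triethylsilyloxy)cycloheptan-1-ol | C=C(C)[C@H]1CC[C@H](C)C(O)(C2(Sc3ccccc3)CC2)C(O[Si](CC)(CC)CC)C1
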